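**Retrosynthetic overview**

- The route rests on ring A of the acacetin half (C4a, C5, C6, C7, C8, C8a). Its oxygens on C5 and C7 flank the biaryl carbon C6, so C5–C6–C7 is a β-ketoester whose α-carbon C6 already carries C8'' of the apigenin half. The crowded biaryl bond is therefore never made by coupling; it begins as the aryl–CH bond of an arylacetate.
- Key disconnection C7–C8: ring A is opened to a 3-acyl-2-methyl-4-pyrone, which is ring C of the acacetin half. The pyrone methyl carbon is C8 and the ester carbonyl is C7.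
- The β-ketoester comes from C5–C6 acylation of the enolate of methyl (5,7,4'-triisopropoxyflavon-8-yl)acetate with a 4-pyrone-3-carbonyl chloride. The acetate is made from apigenin by isopropylation, C8 iodination and Pd coupling with BrZnCH2CO2Me. The pyrone is made from tert-butyl acetoacetate and an arylpropioloyl chloride by C-acylation and 6-endo oxa-Michael closure.
- Ring order: the apigenin rings are bought, the pyrone ring C of the acacetin half is made first, and ring A is closed on it last. BCl3 then frees the three apigenin hydroxyls and keeps the 4'-methyl ether.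

Key step: step 8

Remark: flavone numbering is used, unprimed for the 6-linked acacetin half and double-primed for the 8-linked apigenin half; the SMILES fixes no configuration about the hindered C6–C8'' axis, so the target is taken as the racemate about that axis.

**Route**

Step 1
Reactants: 1 apigenin
Product: 2 5,7,4'-tri-O-isopropylapigenin
Conditions: 2-bromopropane (8 equiv), Cs2CO3 (6 equiv), DMF, 80 °C
Reagents that add atoms: 2-bromopropane, CC(C)Br
Why: Williamson etherification of all three phenols; the chelated 5-OH reacts last and is forced by excess halide, Cs2CO3 and heat.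

Step 2
Reactants: 2 5,7,4'-tri-O-isopropylapigenin
Product: 3 8-iodo-5,7,4'-tri-O-isopropylapigenin
Conditions: N-iodosuccinimide (1.1 equiv), CF3CO2H (cat.), MeCN–CH2Cl2, 0 °C → rt
Reagents that add atoms: N-iodosuccinimide, O=C1CCC(=O)N1I
Why: Electrophilic aromatic iodination; in 5-O-alkylated 5,7-dioxygenated flavones it should go to C8, since C6 sits between two isopropoxy groups and the B ring is deactivated by conjugation with the pyranone.

Step 3
Reactants: 3 8-iodo-5,7,4'-tri-O-isopropylapigenin
Product: 4 methyl 2-(5,7,4'-triisopropoxyflavon-8-yl)acetate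
Conditions: BrZnCH2CO2Me (3 equiv; from BrCH2CO2Me, Zn dust, Me3SiCl cat., THF), Pd2(dba)3 (2.5 mol %), XPhos (10 mol %), THF, 65 °C
Reagents that add atoms: methyl bromoacetate, COC(=O)CBr (converted with Zn into BrZnCH2CO2Me, COC(=O)C[Zn]Br)
Why: Negishi-type Pd-catalysed arylation of a Reformatsky reagent; the bulky biarylphosphine should carry the doubly ortho-substituted iodide through the cycle, and the mild zinc enolate leaves the vinylogous-ester carbonyl of the flavone alone.

Step 4
Reactants: 5 3-(4-methoxyphenyl)propiolic acid; 6 tert-butyl acetoacetate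
Product: 8 tert-butyl 2-acetyl-5-(4-methoxyphenyl)-3-oxopent-4-ynoate (enolised tricarbonyl), via 3-(4-methoxyphenyl)propioloyl chloride 7 (not isolated)
Conditions: 5, (COCl)2, DMF (cat.), CH2Cl2, 0 °C → rt, evaporate; then 6, MgCl2, pyridine, CH2Cl2, 0 °C → rt; 1 M HCl wash
Reagents that add atoms: none
Why: Acid chloride formation followed by C-acylation of the magnesium chelate of the β-ketoester, conditions under which C-acylation is favoured over O-acylation.

Step 5
Reactants: 8 tert-butyl 2-acetyl-5-(4-methoxyphenyl)-3-oxopent-4-ynoate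
Product: 9 tert-butyl 6-(4-methoxyphenyl)-2-methyl-4-oxo-4H-pyran-3-carboxylate
Conditions: Et3N (1.2 equiv), MeCN, 60 °C
Reagents that add atoms: none
Why: 6-endo-dig oxa-Michael addition of the enolised acetyl oxygen to the ynone β-carbon, the closure by which 2-hydroxyaryl ynones give flavones; the ketone enol oxygen is the better nucleophile and attack at the β-carbon is the electronically matched mode.

Step 6
Reactants: 9 tert-butyl 6-(4-methoxyphenyl)-2-methyl-4-oxo-4H-pyran-3-carboxylate
Product: 10 6-(4-methoxyphenyl)-2-methyl-4-oxo-4H-pyran-3-carboxylic acid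
Conditions: CF3CO2H–CH2Cl2 (1:3), rt
Reagents that add atoms: none
Why: Acidolysis of the tert-butyl ester frees the acid without hydroxide, which would open the 4-pyrone, and without hot aqueous acid, which would decarboxylate it.

Step 7
Reactants: 4 methyl 2-(5,7,4'-triisopropoxyflavon-8-yl)acetate; 10 6-(4-methoxyphenyl)-2-methyl-4-oxo-4H-pyran-3-carboxylic acid
Product: 12 methyl 3-[6-(4-methoxyphenyl)-2-methyl-4-oxo-4H-pyran-3-yl]-3-oxo-2-(5,7,4'-triisopropoxyflavon-8-yl)propanoate (racemic), via 6-(4-methoxyphenyl)-2-methyl-4-oxo-4H-pyran-3-carbonyl chloride 11 (not isolated)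
Conditions: 10, (COCl)2, DMF (cat.), CH2Cl2, 0 °C → rt, evaporate; 4, LiN(SiMe3)2 (2.1 equiv), THF, −78 °C, then 11 in THF, −78 → −40 °C; AcOH quench at −40 °C
Reagents that add atoms: none
Why: Crossed Claisen C-acylation of a lithium ester enolate by an acid chloride, in which the second equivalent of base takes up the more acidic product and acyl substitution at −78 °C should outrun proton transfer from the pyrone methyl group; the new α-stereocentre forms as the racemate and is enolisable, so it needs no control.

Step 8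
Reactants: 12 methyl 3-[6-(4-methoxyphenyl)-2-methyl-4-oxo-4H-pyran-3-yl]-3-oxo-2-(5,7,4'-triisopropoxyflavon-8-yl)propanoate
Product: 14 5,7-dihydroxy-4'-methoxy-6-(5'',7'',4'''-triisopropoxyflavon-8''-yl)flavone (racemic about the C6–C8'' axis), via ring A cyclohexane-1,3-dione tautomer 13 (not isolated)
Conditions: LiN(SiMe3)2 (3.5 equiv), THF–DMPU (10:1), −78 °C → 45 °C; then 1 M HCl
Reagents that add atoms: none
Why: Proposed new method: the first equivalent of LiN(SiMe3)2 removes the C6–H of the β-ketoester and a second removes a proton from the pyrone 2-methyl group (C8), which is vinylogously acidified by the C4 carbonyl; the C8 carbanion adds to the ester carbonyl C7, methoxide leaves, and the cyclohexane-1,3-dione 13 enolises at once to the resorcinol, whose dianion is the thermodynamic sink. The closest known reaction types are the base-induced Claisen cyclisation of 3,5,7-triketo esters to acylphloroglucinols, where the attacked ester is likewise part of an enolate, and the aldol and Claisen condensations of the γ-carbanions of 2-methyl-4-pyrones and 2-methylchromones; closing ring A of a flavone this way onto an α-aryl β-ketoester is without precedent. Ring A (C4a, C5, C6, C7, C8, C8a) closes by a 6-exo-trig attack on the ester carbonyl, with the C4a=C8a bond of the pyrone holding C8 and C5 cis. Closure also needs the ester cis to the pyrone across the C5–C6 enolate bond, a rotamer the lithium chelate disfavours, so DMPU is added and the dianion is warmed to let the twisted, fully substituted enolate rotate while cyclisation drains the reactive rotamer. No stereocentre is formed: the C6 centre of 12 is lost on enolisation and the C6–C8'' axis arises as the racemate. The selectivity needed is attack of C8 on C7 in preference to retro-Claisen cleavage at C5 or addition to either pyranone, and it is secured because the C5 ketone is masked as its enolate, the base is non-nucleophilic and only the C7 closure gives a six-membered ring that aromatises irreversibly.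

Step 9
Reactants: 14 5,7-dihydroxy-4'-methoxy-6-(5'',7'',4'''-triisopropoxyflavon-8''-yl)flavone
Product: 15 CNP0302154.0 (5,7-dihydroxy-4'-methoxy-6-(5'',7'',4'''-trihydroxyflavon-8''-yl)flavone, racemic about the axis)
Conditions: BCl3 (10 equiv), CH2Cl2, −78 → 0 °C; then MeOH, water
Reagents that add atoms: none
Why: Lewis-acid dealkylation in which BCl3 cleaves secondary isopropyl aryl ethers (the 5''-ether assisted by chelation to C4''=O) and should leave the unchelated 4'-methyl ether intact.

**Compound list**

1 | apigenin | O=c1cc(-c2ccc(O)cc2)oc2cc(O)cc(O)c12 | starting material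
2 | 5,7,4'-tri-O-isopropylapigenin | CC(C)Oc1ccc(cc1)-c1cc(=O)c2c(OC(C)C)cc(OC(C)C)cc2o1 | intermediate
3 | 8-iodo-5,7,4'-tri-O-isopropylapigenin | CC(C)Oc1ccc(cc1)-c1cc(=O)c2c(OC(C)C)cc(OC(C)C)c(I)c2o1 | intermediate
4 | methyl 2-(5,7,4'-triisopropoxyflavon-8-yl)acetate | COC(=O)Cc1c(OC(C)C)cc(OC(C)C)c2c(=O)cc(-c3ccc(OC(C)C)cc3)oc12 | intermediate
5 | 3-(4-methoxyphenyl)propiolic acid | COc1ccc(cc1)C#CC(O)=O | starting material
6 | tert-butyl acetoacetate | CC(=O)CC(=O)OC(C)(C)C | starting material
7 | 3-(4-methoxyphenyl)propioloyl chloride | COc1ccc(cc1)C#CC(Cl)=O | intermediate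
8 | tert-butyl 2-acetyl-5-(4-methoxyphenyl)-3-oxopent-4-ynoate (drawn as the triketo form; enolised) | COc1ccc(cc1)C#CC(=O)C(C(C)=O)C(=O)OC(C)(C)C | intermediate
9 | tert-butyl 6-(4-methoxyphenyl)-2-methyl-4-oxo-4H-pyran-3-carboxylate | COc1ccc(cc1)-c1cc(=O)c(C(=O)OC(C)(C)C)c(C)o1 | intermediate
10 | 6-(4-methoxyphenyl)-2-methyl-4-oxo-4H-pyran-3-carboxylic acid | COc1ccc(cc1)-c1cc(=O)c(C(O)=O)c(C)o1 | intermediate
11 | 6-(4-methoxyphenyl)-2-methyl-4-oxo-4H-pyran-3-carbonyl chloride | COc1ccc(cc1)-c1cc(=O)c(C(Cl)=O)c(C)o1 | intermediate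
12 | methyl 3-[6-(4-methoxyphenyl)-2-methyl-4-oxo-4H-pyran-3-yl]-3-oxo-2-(5,7,4'-triisopropoxyflavon-8-yl)propanoate (racemic) | COC(=O)C(C(=O)c1c(C)oc(cc1=O)-c1ccc(OC)cc1)c1c(OC(C)C)cc(OC(C)C)c2c(=O)cc(-c3ccc(OC(C)C)cc3)oc12 | intermediate
13 | 2-(4-methoxyphenyl)-6-(5,7,4'-triisopropoxyflavon-8-yl)-6,8-dihydro-4H-chromene-4,5,7-trione (racemic; diketo tautomer of 14) | COc1ccc(cc1)C1=CC(=O)C2=C(O1)CC(=O)C(C2=O)c1c(OC(C)C)cc(OC(C)C)c2c(=O)cc(-c3ccc(OC(C)C)cc3)oc12 | intermediate
14 | 5,7-dihydroxy-4'-methoxy-6-(5'',7'',4'''-triisopropoxyflavon-8''-yl)flavone (racemic axis) | COc1ccc(cc1)-c1cc(=O)c2c(O)c(-c3c(OC(C)C)cc(OC(C)C)c4c(=O)cc(-c5ccc(OC(C)C)cc5)oc34)c(O)cc2o1 | intermediate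
15 | CNP0302154.0, 5,7-dihydroxy-4'-methoxy-6-(5'',7'',4'''-trihydroxyflavon-8''-yl)flavone (racemic axis) | COc1ccc(-c2cc(=O)c3c(O)c(-c4c(O)cc(O)c5c(=O)cc(-c6ccc(O)cc6)oc45)c(O)cc3o2)cc1 | target

**Step count**

Total: 9 steps. Longest linear sequence: 6 steps (steps 1, 2, 3, 7, 8, 9 or steps 4, 5, 6, 7, 8, 9).

**Steps most likely to fail, with fallbacks**

Step 8 (key step). The dianion may not close, because the ester is deactivated as part of the enolate and held away from the pyrone. On warming, retro-Claisen cleavage of the C5–C6 bond or methoxide attack on a pyranone could then take over.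

The fallback makes the biaryl bond by known cross-coupling. It sets out from 3 and comes back at 15.
- Miyaura borylation of 3 (B2pin2, PdCl2(dppf), KOAc, dioxane, 90 °C) should give 5,7,4'-tri-O-isopropylapigenin-8-boronic acid pinacol ester F1.
- Commercial acacetin (COc1ccc(cc1)-c1cc(=O)c2c(O)cc(O)cc2o1) is alkylated at the unchelated 7-OH (2-bromopropane, K2CO3, acetone, reflux) to 7-O-isopropylacacetin F2.
- F2 is iodinated at C6 under the direction of the free 5-OH (BnMe3N·ICl2, CaCO3, CH2Cl2–MeOH) to 6-iodo-7-O-isopropylacacetin F3.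
- F3 is methylated at the 5-OH (Me2SO4, K2CO3, acetone, reflux) to 6-iodo-7-O-isopropyl-5-O-methylacacetin F4.
- Suzuki–Miyaura coupling of F1 with F4 (Pd(OAc)2, SPhos, K3PO4, toluene–water, 100 °C) should give the fully protected biflavone F5.
- BCl3 in CH2Cl2 then cleaves the four isopropyl ethers and, by chelation to C4=O, the 5-methyl ether, spares the 4'-methyl ether and gives 15.

Step 7. The enolate of 4 is hindered and may be O-acylated, or may take a proton from the pyrone methyl group of 11 and trigger ketene-type decomposition of the acid chloride. The product may also suffer retro-Claisen cleavage on work-up.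

The fallback is a Masamune–Brooks decarboxylative Claisen under neutral conditions. It sets out from 4 and 10 and comes back at 12.
- The enolate of 4 (LiN(SiMe3)2, THF, −78 °C) is carboxylated with CO2 to the malonic half-ester 3-methoxy-3-oxo-2-(5,7,4'-triisopropoxyflavon-8-yl)propanoic acid F6, which is kept cold.
- Acid 10 is converted with 1,1'-carbonyldiimidazole (THF, rt) into the acyl imidazolide F7.
- F6 is treated with MgCl2 and Et3N in MeCN and then with F7 at rt; C-acylation of the magnesium malonate and loss of CO2 should give 12.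

Step 3. Oxidative addition and transmetalation at the doubly ortho-substituted C8 iodide may be slow, so that reductive deiodination or self-condensation of the zinc enolate dominates.

The fallback brings in the two-carbon unit as an allyl group and cuts it down. It sets out from 3 and comes back at 4.
- Stille coupling of 3 with allyltributylstannane (Pd(PPh3)4, DMF, 100 °C) should give 8-allyl-5,7,4'-tri-O-isopropylapigenin F8.
- Lemieux–Johnson cleavage (OsO4 cat., NaIO4, 2,6-lutidine, dioxane–water) of the terminal alkene, which is more electron-rich than the C2''=C3'' bond, gives the arylacetaldehyde F9.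
- Pinnick oxidation (NaClO2, NaH2PO4, 2-methyl-2-butene, t-BuOH–water) gives the arylacetic acid F10.
- Esterification with Me3SiCHN2 (MeOH–toluene, rt) gives 4.

**Further compounds**

F1 | step 8 | 5,7,4'-tri-O-isopropylapigenin-8-boronic acid pinacol ester | CC(C)Oc1ccc(cc1)-c1cc(=O)c2c(OC(C)C)cc(OC(C)C)c(B3OC(C)(C)C(C)(C)O3)c2o1
F2 | step 8 | 7-O-isopropylacacetin | COc1ccc(cc1)-c1cc(=O)c2c(O)cc(OC(C)C)cc2o1
F3 | step 8 | 6-iodo-7-O-isopropylacacetin | COc1ccc(cc1)-c1cc(=O)c2c(O)c(I)c(OC(C)C)cc2o1
F4 | step 8 | 6-iodo-7-O-isopropyl-5-O-methylacacetin | COc1ccc(cc1)-c1cc(=O)c2c(OC)c(I)c(OC(C)C)cc2o1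
F5 | step 8 | 7-isopropoxy-5,4'-dimethoxy-6-(5'',7'',4'''-triisopropoxyflavon-8''-yl)flavone (racemic axis) | COc1ccc(cc1)-c1cc(=O)c2c(OC)c(-c3c(OC(C)C)cc(OC(C)C)c4c(=O)cc(-c5ccc(OC(C)C)cc5)oc34)c(OC(C)C)cc2o1
F6 | step 7 | 3-methoxy-3-oxo-2-(5,7,4'-triisopropoxyflavon-8-yl)propanoic acid (racemic) | COC(=O)C(C(O)=O)c1c(OC(C)C)cc(OC(C)C)c2c(=O)cc(-c3ccc(OC(C)C)cc3)oc12
F7 | step 7 | 3-(imidazole-1-carbonyl)-6-(4-methoxyphenyl)-2-methyl-4H-pyran-4-one | COc1ccc(cc1)-c1cc(=O)c(C(=O)n2ccnc2)c(C)o1
F8 | step 3 | 8-allyl-5,7,4'-tri-O-isopropylapigenin | C=CCc1c(OC(C)C)cc(OC(C)C)c2c(=O)cc(-c3ccc(OC(C)C)cc3)oc12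
F9 | step 3 | 2-(5,7,4'-triisopropoxyflavon-8-yl)acetaldehyde | O=CCc1c(OC(C)C)cc(OC(C)C)c2c(=O)cc(-c3ccc(OC(C)C)cc3)oc12
F10 | step 3 | 2-(5,7,4'-triisopropoxyflavon-8-yl)acetic acid | OC(=O)Cc1c(OC(C)C)cc(OC(C)C)c2c(=O)cc(-c3ccc(OC(C)C)cc3)oc12
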